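**Direct plan and its weak points**

A direct plan would reduce ethyl pyruvate A1 enzymatically to ethyl (S)-lactate A2 and etherify it with 4-bromo-2,6-dimethoxyphenol A3 by Mitsunobu inversion to the (R)-ester A4. The ester would become the Weinreb amide A5, a Suzuki coupling with the silyl-protected hydroxypropenyl boronate A6 would give A7, the aryl Grignard reagent A8 would give the silylated ketone A9, and fluoride would free the target.
- The ketoreductase reduction of A1 would spend a step on a commodity chiral-pool ester and build nothing.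
- Carrying the stereocentre from the Mitsunobu step onward would be fragile: its C–H next to a carbonyl group is acidic and would meet an aluminium amide, hot aqueous carbonate and excess Grignard reagent.
- The amide exchange, the bromide/boronate detour and the silyl on/off would be functional-group and protecting-group traffic that only attaches a C3 side chain obtainable already on the phenol.

**Retrosynthetic overview**

The target is cut at the C7–C8 bond: C7 is the ketone carbon on ring A (3,4,5-trimethoxyphenyl); C8 is the stereogenic carbon carrying the methyl group C9 and the ether oxygen to ring B (2,6-dimethoxy-4-(3-hydroxypropenyl)phenyl).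
C8 is an α-aryloxy carbon, so a carboxyl group placed where C7 will sit can leave as CO2 and give a planar, oxygen-stabilised radical; a chiral nickel catalyst joins it to a 3,4,5-trimethoxybenzoyl thioester and sets C8 in the same event.
No ring is built: ring B is bought with its side chain as sinapyl alcohol, ring A as the acid chloride, and the two halves are joined in the last step.
The stereocentre is therefore created last from a racemic acid, so nothing chiral is bought, made enzymatically or carried through basic steps, and no protecting group, halide handle or amide exchange is needed.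

Key step: step 3

Assumption: the sense of induction cannot be predicted for this radical class, so the enantiomer of Ph-BOX [2,2'-(propane-2,2-diyl)bis(4-phenyl-4,5-dihydrooxazole)] is taken to be the one that favours the (R)-ketone; both are commercial, and the first run would show which to use.

**Route**

Step 1
Reactants: 1 (E)-sinapyl alcohol [4-[(E)-3-hydroxyprop-1-en-1-yl]-2,6-dimethoxyphenol]; 2 methyl 2-bromopropanoate (racemic)
Product: 4 rac-2-{4-[(E)-3-hydroxyprop-1-en-1-yl]-2,6-dimethoxyphenoxy}propanoic acid, via methyl aryloxypropanoate 3 (not isolated)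
Conditions: K2CO3 (1.5 equiv), 2 (1.1 equiv), DMF, Ar, 40 °C; then LiOH·H2O (3 equiv), THF/H2O, 0 °C → rt; cold 0.5 M HCl to pH 4, EtOAc
Reagents that add atoms: lithium hydroxide, [Li+].[OH-]
Why: Williamson etherification in which carbonate deprotonates only the phenol, so the phenoxide displaces the activated secondary bromide of 2 by SN2 while the primary allylic alcohol stays free, followed by saponification of the methyl ester in the same flask; no stereocontrol is needed because the acid is used as the racemate.

Step 2
Reactants: 5 3,4,5-trimethoxybenzoyl chloride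
Product: 6 S-(pyridin-2-yl) 3,4,5-trimethoxybenzenecarbothioate
Conditions: pyridine-2-thiol (1.05 equiv), Et3N (1.1 equiv), CH2Cl2, 0 °C → rt; cold aq. NaHCO3 wash, crystallisation
Reagents that add atoms: pyridine-2-thiol, Sc1ccccn1
Why: Acyl substitution (thioesterification) at the soft sulfur of pyridine-2-thiol gives the 2-pyridyl thioester, an acyl donor that zerovalent nickel inserts into but that does not acylate a primary alcohol at room temperature.

Step 3
Reactants: 4 rac-2-{4-[(E)-3-hydroxyprop-1-en-1-yl]-2,6-dimethoxyphenoxy}propanoic acid; 6 S-(pyridin-2-yl) 3,4,5-trimethoxybenzenecarbothioate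
Product: 8 (2R)-2-{4-[(E)-3-hydroxyprop-1-en-1-yl]-2,6-dimethoxyphenoxy}-1-(3,4,5-trimethoxyphenyl)propan-1-one (target CNP0171423.1), via N-hydroxyphthalimide ester 7 (not isolated)
Conditions: N-hydroxyphthalimide (1.05 equiv), N,N'-diisopropylcarbodiimide (DIC, 1.05 equiv), THF, rt; then 6 (1.5 equiv), NiBr2·dme (dme = MeOCH2CH2OMe, 10 mol %), Ph-BOX (12 mol %, the enantiomer that gives (R)-8), Zn dust (2.5 equiv), THF/N,N-dimethylacetamide 1:1, 0 → 10 °C, dark; aq. NH4Cl
Reagents that add atoms: none
Why: Proposed new method: acid 4 is activated in the flask as its N-hydroxyphthalimide ester 7, which takes up one electron from reduced nickel (turned over by zinc), loses CO2 and phthalimide and gives the planar 1-aryloxyethyl radical at C8, so the configuration of racemic 4 is erased; zerovalent nickel carrying the chiral bis(oxazoline) inserts into the C–S bond of 6, the aroyl–nickel species captures the radical, and reductive elimination from trivalent nickel forms the C7–C8 bond. The closest known reaction types are the nickel/zinc decarboxylative ketone synthesis from N-hydroxyphthalimide esters and 2-pyridyl thioesters (achiral bipyridine ligands) and the nickel/bis(oxazoline)-catalysed enantioconvergent reductive acylation of racemic secondary benzylic chlorides with acid chlorides; the new element is their combination on an α-aryloxyalkyl radical, a radical class whose enantioconvergent capture by chiral nickel has precedent in couplings of racemic 1-haloalkyl esters. No ring is closed. The only stereocentre, C8, is set by the catalyst: the C2-symmetric ligand differentiates the two faces of the prochiral radical (small methyl against the large 2,6-dimethoxyaryloxy group) at the capture/reductive-elimination stage, so both enantiomers of 4 should funnel into (R)-8. The step needs cross-selectivity (slow radical release against fast thioester insertion, thioester in excess) and chemoselectivity, which the substrate supports: the electron-rich cinnamyl C=C is a poor trap for the nucleophilic α-oxy radical, the free allylic alcohol is not ionised by nickel without a Lewis acid and is not acylated by a 2-pyridyl thioester at 0–10 °C, and the medium is free of base and light, so the acidic C8–H of the product and the (E)-alkene should stay as formed.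

**Compound list**

1 | (E)-sinapyl alcohol, 4-[(E)-3-hydroxyprop-1-en-1-yl]-2,6-dimethoxyphenol | COc1cc(/C=C/CO)cc(OC)c1O | starting material
2 | methyl 2-bromopropanoate (racemic) | COC(=O)C(C)Br | starting material
3 | methyl rac-2-{4-[(E)-3-hydroxyprop-1-en-1-yl]-2,6-dimethoxyphenoxy}propanoate | COC(=O)C(C)Oc1c(OC)cc(/C=C/CO)cc1OC | intermediate
4 | rac-2-{4-[(E)-3-hydroxyprop-1-en-1-yl]-2,6-dimethoxyphenoxy}propanoic acid | OC(=O)C(C)Oc1c(OC)cc(/C=C/CO)cc1OC | intermediate
5 | 3,4,5-trimethoxybenzoyl chloride | COc1cc(C(Cl)=O)cc(OC)c1OC | starting material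
6 | S-(pyridin-2-yl) 3,4,5-trimethoxybenzenecarbothioate | COc1cc(C(=O)Sc2ccccn2)cc(OC)c1OC | intermediate
7 | 1,3-dioxoisoindolin-2-yl rac-2-{4-[(E)-3-hydroxyprop-1-en-1-yl]-2,6-dimethoxyphenoxy}propanoate | O=C(ON1C(=O)c2ccccc2C1=O)C(C)Oc1c(OC)cc(/C=C/CO)cc1OC | intermediate
8 | (2R)-2-{4-[(E)-3-hydroxyprop-1-en-1-yl]-2,6-dimethoxyphenoxy}-1-(3,4,5-trimethoxyphenyl)propan-1-one (CNP0171423.1) | COc1cc(C(=O)[C@@H](C)Oc2c(OC)cc(/C=C/CO)cc2OC)cc(OC)c1OC | target

**Summary and risks**

Total step count: 3. Longest linear sequence: 2 steps (1 → 4 → 8); step 2 lies on the convergent branch.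

Steps most likely to fail:

1. Step 3 (proposed new method). The chiral nickel centre may discriminate the faces of the 1-aryloxyethyl radical poorly, or the radical may be lost by dimerisation, hydrogen abstraction or β-hydride loss before cross-coupling. The fallback uses known chemistry (chiral pool, then a base-free ketone synthesis), sets out from 1 and comes back at 8. O-Alkylation of 1 with commercial ethyl (2S)-2-(tosyloxy)propanoate (K2CO3, MeCN, 60 °C, SN2 with inversion) should give ethyl (2R)-2-{4-[(E)-3-hydroxyprop-1-en-1-yl]-2,6-dimethoxyphenoxy}propanoate F1. Saponification (LiOH, THF/H2O, 0 °C) should give (2R)-2-{4-[(E)-3-hydroxyprop-1-en-1-yl]-2,6-dimethoxyphenoxy}propanoic acid F2. Thioesterification with thiophenol (EDC·HCl, HOBt, CH2Cl2, 0 °C) should give S-phenyl (2R)-2-{4-[(E)-3-hydroxyprop-1-en-1-yl]-2,6-dimethoxyphenoxy}propanethioate F3. A Liebeskind–Srogl coupling of F3 with 3,4,5-trimethoxyphenylboronic acid [Pd2(dba)3, tri(2-furyl)phosphine, copper thiophene-2-carboxylate Cu(O2CC4H3S), THF, 45 °C] should then form the C7–aryl bond without base and give 8.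

2. Step 1. The electron-rich phenoxide of 1 may oligomerise oxidatively under base before O-alkylation is complete, or 2 may lose HBr and the phenoxide add to the resulting acrylate. The fallback sets out from 2 and comes back at 3. Commercial syringaldehyde is O-alkylated with 2 (K2CO3, DMF, 60 °C) to methyl rac-2-(4-formyl-2,6-dimethoxyphenoxy)propanoate F4. A Wittig reaction with (triphenylphosphoranylidene)acetaldehyde (toluene, 80 °C) should give methyl rac-2-{2,6-dimethoxy-4-[(E)-3-oxoprop-1-en-1-yl]phenoxy}propanoate F5. Luche 1,2-reduction (NaBH4, CeCl3·7H2O, MeOH, 0 °C) should give 3, which is saponified as in step 1.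

3. Step 2. The thioester may hydrolyse on aqueous work-up or storage, so that the acyl donor reaches the key step impure. The fallback sets out from 5 and comes back at 8. Compound 5 is condensed with glutarimide (Et3N, cat. DMAP, CH2Cl2) to the bench-stable twisted amide 1-(3,4,5-trimethoxybenzoyl)piperidine-2,6-dione F6. F6 replaces 6 in step 3, where zerovalent nickel inserts into its N–C(O) bond, a known mode of acyl transfer in nickel-catalysed reductive ketone syntheses, and coupling with 7 gives 8.

**Further compounds**

F1 | step 3 | ethyl (2R)-2-{4-[(E)-3-hydroxyprop-1-en-1-yl]-2,6-dimethoxyphenoxy}propanoate | CCOC(=O)[C@@H](C)Oc1c(OC)cc(/C=C/CO)cc1OC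
F2 | step 3 | (2R)-2-{4-[(E)-3-hydroxyprop-1-en-1-yl]-2,6-dimethoxyphenoxy}propanoic acid | OC(=O)[C@@H](C)Oc1c(OC)cc(/C=C/CO)cc1OC
F3 | step 3 | S-phenyl (2R)-2-{4-[(E)-3-hydroxyprop-1-en-1-yl]-2,6-dimethoxyphenoxy}propanethioate | O=C(Sc1ccccc1)[C@@H](C)Oc1c(OC)cc(/C=C/CO)cc1OC
F4 | step 1 | methyl rac-2-(4-formyl-2,6-dimethoxyphenoxy)propanoate | COC(=O)C(C)Oc1c(OC)cc(C=O)cc1OC
F5 | step 1 | methyl rac-2-{2,6-dimethoxy-4-[(E)-3-oxoprop-1-en-1-yl]phenoxy}propanoate | COC(=O)C(C)Oc1c(OC)cc(/C=C/C=O)cc1OC
F6 | step 2 | 1-(3,4,5-trimethoxybenzoyl)piperidine-2,6-dione | COc1cc(C(=O)N2C(=O)CCCC2=O)cc(OC)c1OC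
A1 | direct plan | ethyl pyruvate | CCOC(=O)C(C)=O
A2 | direct plan | ethyl (2S)-2-hydroxypropanoate, ethyl (S)-lactate | CCOC(=O)[C@H](C)O
A3 | direct plan | 4-bromo-2,6-dimethoxyphenol | COc1cc(Br)cc(OC)c1O
A4 | direct plan | ethyl (2R)-2-(4-bromo-2,6-dimethoxyphenoxy)propanoate | CCOC(=O)[C@@H](C)Oc1c(OC)cc(Br)cc1OC
A5 | direct plan | (2R)-2-(4-bromo-2,6-dimethoxyphenoxy)-N-methoxy-N-methylpropanamide | CON(C)C(=O)[C@@H](C)Oc1c(OC)cc(Br)cc1OC
A6 | direct plan | (E)-2-[3-(tert-butyldimethylsilyloxy)prop-1-en-1-yl]-4,4,5,5-tetramethyl-1,3,2-dioxaborolane | CC(C)(C)[Si](C)(C)OC/C=C/B1OC(C)(C)C(C)(C)O1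
A7 | direct plan | (2R)-2-{4-[(E)-3-(tert-butyldimethylsilyloxy)prop-1-en-1-yl]-2,6-dimethoxyphenoxy}-N-methoxy-N-methylpropanamide | CON(C)C(=O)[C@@H](C)Oc1c(OC)cc(/C=C/CO[Si](C)(C)C(C)(C)C)cc1OC
A8 | direct plan | 3,4,5-trimethoxyphenylmagnesium bromide | COc1cc([Mg]Br)cc(OC)c1OC
A9 | direct plan | (2R)-2-{4-[(E)-3-(tert-butyldimethylsilyloxy)prop-1-en-1-yl]-2,6-dimethoxyphenoxy}-1-(3,4,5-trimethoxyphenyl)propan-1-one | COc1cc(C(=O)[C@@H](C)Oc2c(OC)cc(/C=C/CO[Si](C)(C)C(C)(C)C)cc2OC)cc(OC)c1OC
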